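- Sunday's flask takes the largest charge of E, with J and D as in Saturday's and Friday's, so you need to know what a bigger charge does to the percent standing as Z.

common to all: J 0.0525 M

| flask | E | D | remark | time |
|---|---|---|---|---|
| dawn | 0.012 M | 0.10 M | run made earlier |  |
| autumn | 0.033 M | 0.10 M | run made earlier |  |
| Saturday's | 0.020 M | 0.100 M |  | 6.0 h |
| Friday's | 0.030 M | 0.100 M |  | 6.0 h |
| Sunday's | 0.050 M | 0.100 M |  | 6.0 h |

| run | time / h | Z / % |
|---|---|---|
| dawn | 0.667 | 8.4 |
| dawn | 1.33 | 12.4 |
| dawn | 2.00 | 14.1 |
| dawn | 3.00 | 14.5 |
| dawn | 4.00 | 13.0 |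
| autumn | 0.333 | 5.8 |
| autumn | 0.500 | 6.3 |
| autumn | 1.00 | 10.2 |
| autumn | 1.50 | 13.3 |
| autumn | 2.50 | 14.1 |
| autumn | 4.00 | 12.7 |

(standard deviation of a reading: 0.5 percentage points)

- what was read earlier has a scatter of 0.5 percentage points, one standard deviation
- "hardly changes" means that all values lie within two and a half points (for a concentration: within two and a half percent of the largest)

- [Z] at the end for Saturday's, Friday's, Sunday's, in this order
- how that number moves from the first to the last of them (falls all the way / falls, then rises / hardly changes / rises all the way / rises, then falls)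

- Fold the two earlier runs into S = 0.977, the charge response: the percent of charged E standing as Z in the autumn run over that in the dawn run, both at 4.00 h.
- S near 1 means that the percent standing as Z did not follow the charge: the two readings differ by 0.3 percentage points, less than the scatter of 0.5 points, although the autumn charge is 2.75 times the dawn charge.
- My reckoning multiplies S by the charge ratio: W = 2.44 for Sunday's over Saturday's and H = 1.47 for Friday's over Saturday's. Since W exceeds H and H exceeds 1, I expect [Z] to rise all the way.
- The peak readings test S: the autumn 14.1% over the dawn 14.5% gives 0.972, though at different times.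
- S still isn't enough, because it sets ratios and no level, the readings stop at 4.00 h, and Sunday's E over J of 0.952 exceeds the autumn run's 0.629.
- The forecast gives 0.0021 M, 0.0032 M and 0.0053 M, shape rises all the way, holding that “[Z] scales with E charged”. Its Sunday's-to-Saturday's ratio of 2.52 is larger than my W.

- The flask gives 0.00250 M, 0.00363 M and 0.00566 M, shape rises all the way, each higher than the forecast.

    E + J ⇌ Z (K = 7.50 M⁻¹, k = 0.0610 M⁻¹ min⁻¹)
    D + J ⇌ L (K = 17.0 M⁻¹, k = 0.0660 M⁻¹ min⁻¹)
    E → G (k = 3.30 × 10⁻⁶ min⁻¹)
    Z ⇌ Q (K = 1.20, k = 0.00190 min⁻¹)

- Sunday's [Z] over Saturday's comes to 2.26, less than W. At 6.00 h, Sunday's flask keeps 37% of its J unbound, against 42% in Saturday's flask. Applied to Saturday's 0.00250 M, H gives 0.00367 M for Friday's flask, which holds 0.00363 M.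

(The readings stem from a simulated flask with constants of no real substance; scatter was added.)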